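**Strategy**

Ring C of the flavanone is cut between C3 and C4. The array C4(=O)–C3H2–C2(H)(aryl)–O1 is the formal adduct of an aldehyde C–H bond across a 1,1-disubstituted aryl enol ether, so an enantioselective rhodium-catalysed intramolecular hydroacylation closes the dihydropyranone ring, forms C3–C4 and sets C2 (S) in one redox-neutral operation. The precursor is a hexasubstituted 2-(1-arylvinyloxy)benzaldehyde. It is built on phloroglucinol, whose symmetry makes every ring substitution unambiguous: ester methylenation gives the enol ether, and three directed ortho-metalations bring in prenyl, the (R)-lavandulyl group (Evans alkylation, then Negishi coupling) and the formyl group.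

Key step: step 14

Assumption: the sense of induction in step 14 cannot be predicted with confidence; the enantiomer of DTBM-SEGPHOS that leads to 2S is the one taken.

Abbreviations: TBS = tert-butyldimethylsilyl, MOM = methoxymethyl. All enol ether intermediates (15 to 23) should be purified on triethylamine-deactivated silica.

**Route**

Step 1
Reactants: 1 (S)-4-benzyl-2-oxazolidinone; 2 3-methylbut-2-enoyl chloride
Product: 3 (S)-4-benzyl-3-(3-methylbut-2-enoyl)oxazolidin-2-one
Conditions: n-BuLi, THF, −78 °C; then 2, −78 to 0 °C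
Reagents that add atoms: none
Why: N-acylation of the lithiated oxazolidinone with an acid chloride is the standard loading of an Evans auxiliary and leaves the trisubstituted alkene untouched.

Step 2
Reactants: 3 (S)-4-benzyl-3-(3-methylbut-2-enoyl)oxazolidin-2-one; 4 prenyl bromide (1-bromo-3-methylbut-2-ene)
Product: 6 (S)-4-benzyl-3-[(2S)-5-methyl-2-(prop-1-en-2-yl)hex-4-enoyl]oxazolidin-2-one, via sodium dienolate 5 (not isolated)
Conditions: NaN(SiMe3)2, THF, −78 °C; then 4, −78 to −40 °C
Reagents that add atoms: none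
Why: Evans asymmetric alkylation in its deconjugative form: γ-deprotonation of the s-cis enoyl imide should give the chelated Z(O)-dienolate 5, which reacts at the α-carbon on the face opposite the benzyl group of the (S)-auxiliary and so sets the 2S centre (the future R-configured lavandulyl carbon, the descriptor changing only through CIP priorities).

Step 3
Reactants: 6 (S)-4-benzyl-3-[(2S)-5-methyl-2-(prop-1-en-2-yl)hex-4-enoyl]oxazolidin-2-one
Product: 7 (S)-lavandulol, (2S)-5-methyl-2-(prop-1-en-2-yl)hex-4-en-1-ol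
Conditions: LiBH4, MeOH (1 equiv), Et2O, 0 °C
Reagents that add atoms: none
Why: Reductive cleavage of the N-acyloxazolidinone with LiBH4 should give the primary alcohol and return auxiliary 1 without epimerising the α-centre or touching the alkenes.

Step 4
Reactants: 7 (S)-lavandulol
Product: 8 (S)-lavandulyl iodide, (3S)-3-(iodomethyl)-2,6-dimethylhepta-1,5-diene
Conditions: I2, PPh3, imidazole, CH2Cl2, 0 °C
Reagents that add atoms: iodine, [I][I]
Why: Appel-type iodination replaces the primary hydroxyl by iodide in an SN2 step that does not involve the neighbouring stereocentre.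

Step 5
Reactants: 9 2,4-dihydroxybenzoic acid
Product: 10 tert-butyldimethylsilyl 2,4-bis(tert-butyldimethylsilyloxy)benzoate
Conditions: TBSCl (3.3 equiv), imidazole, DMF, rt
Reagents that add atoms: tert-butyldimethylsilyl chloride, CC(C)(C)[Si](C)(C)Cl
Why: Silylation with TBSCl and imidazole caps both phenols and the acid, and aryl silyl ethers are poor directors of ortho-metalation, which later keeps ring B out of the lithiation steps.

Step 6
Reactants: 10 tert-butyldimethylsilyl 2,4-bis(tert-butyldimethylsilyloxy)benzoate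
Product: 11 2,4-bis(tert-butyldimethylsilyloxy)benzoyl chloride
Conditions: (COCl)2, DMF (cat.), CH2Cl2, 0 °C to rt
Reagents that add atoms: oxalyl chloride, O=C(Cl)C(=O)Cl
Why: Silyl esters are converted directly into acid chlorides by oxalyl chloride and catalytic DMF (Vilsmeier-type chloroiminium) under neutral conditions, so the aryl silyl ethers should be kept.

Step 7
Reactants: 12 phloroglucinol
Product: 13 3,5-bis(methoxymethoxy)phenol
Conditions: MOMCl (2.0 equiv), i-Pr2NEt, DMF, 0 °C to rt; chromatographic separation from the mono- and tris-ethers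
Reagents that add atoms: chloromethyl methyl ether, COCCl
Why: O-alkylation of the phenol with MOMCl is statistical, but the bis-ether is the main component with two equivalents and is separable, the other ethers being recyclable.

Step 8
Reactants: 13 3,5-bis(methoxymethoxy)phenol; 11 2,4-bis(tert-butyldimethylsilyloxy)benzoyl chloride
Product: 14 3,5-bis(methoxymethoxy)phenyl 2,4-bis(tert-butyldimethylsilyloxy)benzoate
Conditions: Et3N, DMAP (cat.), CH2Cl2, 0 °C to rt
Reagents that add atoms: none
Why: DMAP-catalysed esterification of the single free phenol with the acid chloride joins ring B and the future C2 to the oxygen that becomes O1.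

Step 9
Reactants: 14 3,5-bis(methoxymethoxy)phenyl 2,4-bis(tert-butyldimethylsilyloxy)benzoate
Product: 15 1-({1-[2,4-bis(tert-butyldimethylsilyloxy)phenyl]ethenyl}oxy)-3,5-bis(methoxymethoxy)benzene
Conditions: Tebbe reagent Cp2Ti(μ-CH2)(μ-Cl)AlMe2, pyridine, THF–toluene, −40 to 0 °C; aq NaOH work-up, basic alumina
Reagents that add atoms: Tebbe reagent, C[Al-]1(C)C[Ti]([Cl+]1)(C1C=CC=C1)C1C=CC=C1
Why: Tebbe methylenation converts an aryl benzoate into the aryl 1-arylvinyl ether by [2+2] addition of the titanium methylidene to the carbonyl and cycloreversion, and tolerates MOM and silyl ethers.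

Step 10
Reactants: 15 1-({1-[2,4-bis(tert-butyldimethylsilyloxy)phenyl]ethenyl}oxy)-3,5-bis(methoxymethoxy)benzene; 4 prenyl bromide
Product: 17 5-({1-[2,4-bis(tert-butyldimethylsilyloxy)phenyl]ethenyl}oxy)-1,3-bis(methoxymethoxy)-2-(3-methylbut-2-enyl)benzene, via aryllithium 16 (not isolated)
Conditions: n-BuLi, TMEDA, THF, −20 °C; then CuBr·SMe2 (10 mol %), 4, −78 °C to rt
Reagents that add atoms: none
Why: Directed ortho-metalation should take the C–H bond between the two MOM ethers, the most acidic and doubly coordinated site, and copper-catalysed SN2 allylation of the aryllithium with prenyl bromide gives the linear prenyl arene.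

Step 11
Reactants: 17 5-({1-[2,4-bis(tert-butyldimethylsilyloxy)phenyl]ethenyl}oxy)-1,3-bis(methoxymethoxy)-2-(3-methylbut-2-enyl)benzene
Product: 19 1-({1-[2,4-bis(tert-butyldimethylsilyloxy)phenyl]ethenyl}oxy)-2-iodo-3,5-bis(methoxymethoxy)-4-(3-methylbut-2-enyl)benzene, via aryllithium 18 (not isolated)
Conditions: s-BuLi, TMEDA, THF, −78 °C; then ICH2CH2I, −78 °C to rt
Reagents that add atoms: 1,2-diiodoethane, ICCI
Why: The second directed ortho-metalation can only take one of the two equivalent C–H bonds between a MOM ether and the vinyloxy group, and 1,2-diiodoethane iodinates the aryllithium without touching the enol ether or the prenyl alkene.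

Step 12
Reactants: 19 1-({1-[2,4-bis(tert-butyldimethylsilyloxy)phenyl]ethenyl}oxy)-2-iodo-3,5-bis(methoxymethoxy)-4-(3-methylbut-2-enyl)benzene; 8 (S)-lavandulyl iodide
Product: 21 1-({1-[2,4-bis(tert-butyldimethylsilyloxy)phenyl]ethenyl}oxy)-3,5-bis(methoxymethoxy)-4-(3-methylbut-2-enyl)-2-[(2R)-5-methyl-2-(prop-1-en-2-yl)hex-4-enyl]benzene, via alkylzinc iodide 20 (not isolated)
Conditions: 8, Zn dust, LiCl, THF, 40 °C; then 19, Pd(OAc)2 (3 mol %), SPhos (6 mol %), THF, 40 °C
Reagents that add atoms: none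
Why: Negishi coupling: zinc insertion into the primary iodide gives an alkylzinc whose β-stereocentre is configurationally stable, and after oxidative addition of the hindered aryl iodide to zerovalent palladium the SPhos complex should transmetalate and eliminate reductively faster than β-hydride elimination.

Step 13
Reactants: 21 1-({1-[2,4-bis(tert-butyldimethylsilyloxy)phenyl]ethenyl}oxy)-3,5-bis(methoxymethoxy)-4-(3-methylbut-2-enyl)-2-[(2R)-5-methyl-2-(prop-1-en-2-yl)hex-4-enyl]benzene
Product: 23 2-({1-[2,4-bis(tert-butyldimethylsilyloxy)phenyl]ethenyl}oxy)-4,6-bis(methoxymethoxy)-5-(3-methylbut-2-enyl)-3-[(2R)-5-methyl-2-(prop-1-en-2-yl)hex-4-enyl]benzaldehyde, via aryllithium 22 (not isolated)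
Conditions: s-BuLi, TMEDA, THF, −78 °C; then DMF, −78 to 0 °C; aq NH4Cl
Reagents that add atoms: N,N-dimethylformamide, CN(C)C=O
Why: The last ring C–H bond, flanked by a MOM ether and the vinyloxy oxygen, is removed by directed ortho-metalation and the aryllithium is formylated with DMF (Bouveault-type formylation), which places the aldehyde next to the enol ether under base only.

Step 14
Reactants: 23 2-({1-[2,4-bis(tert-butyldimethylsilyloxy)phenyl]ethenyl}oxy)-4,6-bis(methoxymethoxy)-5-(3-methylbut-2-enyl)-3-[(2R)-5-methyl-2-(prop-1-en-2-yl)hex-4-enyl]benzaldehyde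
Product: 24 (2S)-2-[2,4-bis(tert-butyldimethylsilyloxy)phenyl]-5,7-bis(methoxymethoxy)-6-(3-methylbut-2-enyl)-8-[(2R)-5-methyl-2-(prop-1-en-2-yl)hex-4-enyl]chroman-4-one
Conditions: [Rh(cod)Cl]2 (2.5 mol %), DTBM-SEGPHOS (5.5 mol %, enantiomer matched to the required C2 configuration), NaB[3,5-(CF3)2C6H3]4 (5 mol %), 1,4-dioxane, 60 °C
Reagents that add atoms: none
Why: Proposed new method: the cationic monovalent rhodium bisphosphine complex adds oxidatively into the aldehyde C–H bond of 23, the tethered enol ether inserts into the Rh–H bond with hydride going to the oxygen-bearing carbon (C2) and rhodium to the terminal CH2 (C3), and reductive elimination from the seven-membered acyl(alkyl)rhodacycle forms the C3–C4 bond and returns the catalyst. The closest known reaction type is the rhodium-catalysed enantioselective intramolecular hydroacylation of 1,1-disubstituted alkenes, which turns 2-(1-substituted vinyl)benzaldehydes into 3-substituted indanones and ortho-(2-substituted allyl)benzaldehydes into 3-substituted tetralones; an enol ether oxygen in the tether is what has not been shown. Ring C is closed in the 6-endo-trig mode. The C2 stereocentre is set in the hydride insertion, where the chiral bisphosphine chooses the enantioface of the enol ether; the lavandulyl centre is six bonds away and should not interfere, so the 2S/2R ratio is under catalyst control. The step needs endo regioselectivity over exo closure to a 2-methyl-2-arylbenzofuran-3-one, and chemoselectivity over decarbonylation and over the prenyl and lavandulyl alkenes. The 1,1-disubstituted alkene disfavours the tertiary alkyl–rhodium bond that exo closure requires, the polarity of the enol ether matches hydride delivery to C2, the flanking MOM ether can hold the acyl rhodium hydride by chelation, and the other alkenes cannot reach the metal without a strained ring.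

Step 15
Reactants: 24 (2S)-2-[2,4-bis(tert-butyldimethylsilyloxy)phenyl]-5,7-bis(methoxymethoxy)-6-(3-methylbut-2-enyl)-8-[(2R)-5-methyl-2-(prop-1-en-2-yl)hex-4-enyl]chroman-4-one
Product: 25 Kushenol B
Conditions: 3 M aq HCl, MeOH–THF, 40 °C
Reagents that add atoms: none
Why: Acid-catalysed acetal exchange should remove the two MOM ethers and acidic methanolysis the two aryl silyl ethers in one operation, under non-basic conditions that avoid opening the flavanone to the chalcone.

**Compound list**

1 | (S)-4-benzyl-2-oxazolidinone | O=C1N[C@@H](Cc2ccccc2)CO1 | starting material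
2 | 3-methylbut-2-enoyl chloride | CC(C)=CC(=O)Cl | starting material
3 | (S)-4-benzyl-3-(3-methylbut-2-enoyl)oxazolidin-2-one | CC(C)=CC(=O)N1[C@@H](Cc2ccccc2)COC1=O | intermediate
4 | prenyl bromide (1-bromo-3-methylbut-2-ene) | CC(C)=CCBr | starting material
5 | sodium Z(O)-dienolate of 3 (not isolated) | [Na+].[O-]/C(=C\C(C)=C)N1[C@@H](Cc2ccccc2)COC1=O | intermediate
6 | (S)-4-benzyl-3-[(2S)-5-methyl-2-(prop-1-en-2-yl)hex-4-enoyl]oxazolidin-2-one | C=C(C)[C@H](CC=C(C)C)C(=O)N1[C@@H](Cc2ccccc2)COC1=O | intermediate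
7 | (S)-lavandulol, (2S)-5-methyl-2-(prop-1-en-2-yl)hex-4-en-1-ol | C=C(C)[C@H](CC=C(C)C)CO | intermediate
8 | (S)-lavandulyl iodide, (3S)-3-(iodomethyl)-2,6-dimethylhepta-1,5-diene | C=C(C)[C@H](CC=C(C)C)CI | intermediate
9 | 2,4-dihydroxybenzoic acid | O=C(O)c1ccc(O)cc1O | starting material
10 | tert-butyldimethylsilyl 2,4-bis(tert-butyldimethylsilyloxy)benzoate | CC(C)(C)[Si](C)(C)OC(=O)c1ccc(O[Si](C)(C)C(C)(C)C)cc1O[Si](C)(C)C(C)(C)C | intermediate
11 | 2,4-bis(tert-butyldimethylsilyloxy)benzoyl chloride | O=C(Cl)c1ccc(O[Si](C)(C)C(C)(C)C)cc1O[Si](C)(C)C(C)(C)C | intermediate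
12 | phloroglucinol | Oc1cc(O)cc(O)c1 | starting material
13 | 3,5-bis(methoxymethoxy)phenol | COCOc1cc(O)cc(OCOC)c1 | intermediate
14 | 3,5-bis(methoxymethoxy)phenyl 2,4-bis(tert-butyldimethylsilyloxy)benzoate | COCOc1cc(OCOC)cc(OC(=O)c2ccc(O[Si](C)(C)C(C)(C)C)cc2O[Si](C)(C)C(C)(C)C)c1 | intermediate
15 | 1-({1-[2,4-bis(tert-butyldimethylsilyloxy)phenyl]ethenyl}oxy)-3,5-bis(methoxymethoxy)benzene | COCOc1cc(OCOC)cc(OC(=C)c2ccc(O[Si](C)(C)C(C)(C)C)cc2O[Si](C)(C)C(C)(C)C)c1 | intermediate
16 | aryllithium from 15, lithium on the carbon between the two MOM ethers (not isolated) | [Li]c1c(OCOC)cc(OC(=C)c2ccc(O[Si](C)(C)C(C)(C)C)cc2O[Si](C)(C)C(C)(C)C)cc1OCOC | intermediate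
17 | 5-({1-[2,4-bis(tert-butyldimethylsilyloxy)phenyl]ethenyl}oxy)-1,3-bis(methoxymethoxy)-2-(3-methylbut-2-enyl)benzene | CC(C)=CCc1c(OCOC)cc(OC(=C)c2ccc(O[Si](C)(C)C(C)(C)C)cc2O[Si](C)(C)C(C)(C)C)cc1OCOC | intermediate
18 | aryllithium from 17, lithium between a MOM ether and the vinyloxy group (not isolated) | [Li]c1c(OCOC)c(CC=C(C)C)c(OCOC)cc1OC(=C)c1ccc(O[Si](C)(C)C(C)(C)C)cc1O[Si](C)(C)C(C)(C)C | intermediate
19 | 1-({1-[2,4-bis(tert-butyldimethylsilyloxy)phenyl]ethenyl}oxy)-2-iodo-3,5-bis(methoxymethoxy)-4-(3-methylbut-2-enyl)benzene | Ic1c(OCOC)c(CC=C(C)C)c(OCOC)cc1OC(=C)c1ccc(O[Si](C)(C)C(C)(C)C)cc1O[Si](C)(C)C(C)(C)C | intermediate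
20 | [(2S)-5-methyl-2-(prop-1-en-2-yl)hex-4-enyl]zinc iodide (not isolated) | C=C(C)[C@H](CC=C(C)C)C[Zn]I | intermediate
21 | 1-({1-[2,4-bis(tert-butyldimethylsilyloxy)phenyl]ethenyl}oxy)-3,5-bis(methoxymethoxy)-4-(3-methylbut-2-enyl)-2-[(2R)-5-methyl-2-(prop-1-en-2-yl)hex-4-enyl]benzene | C=C(C)[C@H](CC=C(C)C)Cc1c(OCOC)c(CC=C(C)C)c(OCOC)cc1OC(=C)c1ccc(O[Si](C)(C)C(C)(C)C)cc1O[Si](C)(C)C(C)(C)C | intermediate
22 | aryllithium from 21, lithium at the last ring position (not isolated) | C=C(C)[C@H](CC=C(C)C)Cc1c(OCOC)c(CC=C(C)C)c(OCOC)c([Li])c1OC(=C)c1ccc(O[Si](C)(C)C(C)(C)C)cc1O[Si](C)(C)C(C)(C)C | intermediate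
23 | 2-({1-[2,4-bis(tert-butyldimethylsilyloxy)phenyl]ethenyl}oxy)-4,6-bis(methoxymethoxy)-5-(3-methylbut-2-enyl)-3-[(2R)-5-methyl-2-(prop-1-en-2-yl)hex-4-enyl]benzaldehyde | C=C(C)[C@H](CC=C(C)C)Cc1c(OCOC)c(CC=C(C)C)c(OCOC)c(C=O)c1OC(=C)c1ccc(O[Si](C)(C)C(C)(C)C)cc1O[Si](C)(C)C(C)(C)C | intermediate
24 | (2S)-2-[2,4-bis(tert-butyldimethylsilyloxy)phenyl]-5,7-bis(methoxymethoxy)-6-(3-methylbut-2-enyl)-8-[(2R)-5-methyl-2-(prop-1-en-2-yl)hex-4-enyl]chroman-4-one | C=C(C)[C@H](CC=C(C)C)Cc1c(OCOC)c(CC=C(C)C)c(OCOC)c2c1O[C@H](c1ccc(O[Si](C)(C)C(C)(C)C)cc1O[Si](C)(C)C(C)(C)C)CC2=O | intermediate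
25 | Kushenol B, (2S)-2-(2,4-dihydroxyphenyl)-5,7-dihydroxy-6-(3-methylbut-2-enyl)-8-[(2R)-5-methyl-2-(prop-1-en-2-yl)hex-4-enyl]chroman-4-one | C=C(C)[C@H](CC=C(C)C)Cc1c(O)c(CC=C(C)C)c(O)c2c1O[C@H](c1ccc(O)cc1O)CC2=O | target

**Step count**

Total: 15 steps. Longest linear sequence: 10 steps (steps 5, 6 and 8 to 15, from 2,4-dihydroxybenzoic acid 9).

**Steps most likely to fail**

1. Step 14 (proposed new method). The acyl rhodium hydride may decarbonylate and poison the catalyst as a rhodium carbonyl. Insertion may go exo to the benzofuranone. The Lewis-acidic metal may trigger a Prins-type attack of the enol ether on the aldehyde. Enantioface selection may be low.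
Fallback (known chemistry, sets out from 21, comes back at 25): ring C is closed by the classical chalcone route, in which O1–C2 is formed last. Aryllithium 22, generated from 21 as in step 13, is quenched with N-methoxy-N-methylacetamide to give the aryl methyl ketone F1. Mild hydrolysis of the enol ether (pyridinium p-toluenesulfonate, wet acetone, rt) frees the 2'-hydroxyacetophenone F2. Claisen–Schmidt condensation with commercial 2,4-bis(methoxymethoxy)benzaldehyde (KOH, EtOH, rt) gives the 2'-hydroxychalcone F3. Oxa-Michael cyclisation (NaOAc, EtOH, reflux) gives the tetra-MOM flavanone as a pair of C2 diastereomers. The 2S isomer F4 is separated by preparative HPLC, and the 2R isomer is re-equilibrated through the chalcone under the same conditions. The acid treatment of step 15 then gives 25.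

2. Step 10. n-BuLi may add to the styrene-type double bond of the enol ether, attack silicon of the aryl silyl ethers, or metalate next to the vinyloxy group instead of between the MOM ethers.
Fallback (sets out from 13, comes back at 17): prenyl is introduced before the enol ether exists. Phenol 13 is silylated (i-Pr3SiCl, imidazole, DMF) to the triisopropylsilyl ether F5, whose bulky silyloxy group blocks both of its ortho positions, so that n-BuLi should metalate only between the MOM ethers. Copper-catalysed prenylation with 4 gives the prenyl arene F6. Bu4NF in THF removes the silyl group to give 3,5-bis(methoxymethoxy)-4-prenylphenol F7. Acylation with 11 (Et3N, DMAP) gives the ester F8, and Tebbe methylenation as in step 9 gives 17.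

3. Step 15. Brønsted acid may erode the C2 configuration, by ring opening to the chalcone or by ionisation of the benzylic C2–O1 bond next to the electron-rich ring B. It may also cyclise the prenyl or isopropenyl groups onto the neighbouring phenols.
Fallback (sets out from 24, comes back at 25): the unmasking is done in two stages without Brønsted acid. TMSOTf and 2,2'-bipyridyl in CH3CN at 0 °C convert the two aryl MOM ethers into aryl trimethylsilyl ethers, which water hydrolyses to the 5,7-dihydroxyflavanone F9. KHF2 in MeOH at rt then removes the two aryl TBS ethers to give 25.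

**Further compounds**

F1 | step 14 | 1-[2-({1-[2,4-bis(tert-butyldimethylsilyloxy)phenyl]ethenyl}oxy)-4,6-bis(methoxymethoxy)-5-(3-methylbut-2-enyl)-3-[(2R)-5-methyl-2-(prop-1-en-2-yl)hex-4-enyl]phenyl]ethanone | C=C(C)[C@H](CC=C(C)C)Cc1c(OCOC)c(CC=C(C)C)c(OCOC)c(C(C)=O)c1OC(=C)c1ccc(O[Si](C)(C)C(C)(C)C)cc1O[Si](C)(C)C(C)(C)C
F2 | step 14 | 1-[2-hydroxy-4,6-bis(methoxymethoxy)-5-(3-methylbut-2-enyl)-3-[(2R)-5-methyl-2-(prop-1-en-2-yl)hex-4-enyl]phenyl]ethanone | C=C(C)[C@H](CC=C(C)C)Cc1c(OCOC)c(CC=C(C)C)c(OCOC)c(C(C)=O)c1O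
F3 | step 14 | (E)-3-[2,4-bis(methoxymethoxy)phenyl]-1-[2-hydroxy-4,6-bis(methoxymethoxy)-5-(3-methylbut-2-enyl)-3-[(2R)-5-methyl-2-(prop-1-en-2-yl)hex-4-enyl]phenyl]prop-2-en-1-one | C=C(C)[C@H](CC=C(C)C)Cc1c(OCOC)c(CC=C(C)C)c(OCOC)c(C(=O)/C=C/c2ccc(OCOC)cc2OCOC)c1O
F4 | step 14 | (2S)-2-[2,4-bis(methoxymethoxy)phenyl]-5,7-bis(methoxymethoxy)-6-(3-methylbut-2-enyl)-8-[(2R)-5-methyl-2-(prop-1-en-2-yl)hex-4-enyl]chroman-4-one | C=C(C)[C@H](CC=C(C)C)Cc1c(OCOC)c(CC=C(C)C)c(OCOC)c2c1O[C@H](c1ccc(OCOC)cc1OCOC)CC2=O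
F5 | step 10 | [3,5-bis(methoxymethoxy)phenoxy]triisopropylsilane | COCOc1cc(OCOC)cc(O[Si](C(C)C)(C(C)C)C(C)C)c1
F6 | step 10 | [3,5-bis(methoxymethoxy)-4-(3-methylbut-2-enyl)phenoxy]triisopropylsilane | COCOc1cc(O[Si](C(C)C)(C(C)C)C(C)C)cc(OCOC)c1CC=C(C)C
F7 | step 10 | 3,5-bis(methoxymethoxy)-4-(3-methylbut-2-enyl)phenol | COCOc1cc(O)cc(OCOC)c1CC=C(C)C
F8 | step 10 | 3,5-bis(methoxymethoxy)-4-(3-methylbut-2-enyl)phenyl 2,4-bis(tert-butyldimethylsilyloxy)benzoate | COCOc1cc(OC(=O)c2ccc(O[Si](C)(C)C(C)(C)C)cc2O[Si](C)(C)C(C)(C)C)cc(OCOC)c1CC=C(C)C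
F9 | step 15 | (2S)-2-[2,4-bis(tert-butyldimethylsilyloxy)phenyl]-5,7-dihydroxy-6-(3-methylbut-2-enyl)-8-[(2R)-5-methyl-2-(prop-1-en-2-yl)hex-4-enyl]chroman-4-one | C=C(C)[C@H](CC=C(C)C)Cc1c(O)c(CC=C(C)C)c(O)c2c1O[C@H](c1ccc(O[Si](C)(C)C(C)(C)C)cc1O[Si](C)(C)C(C)(C)C)CC2=O
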